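**Retrosynthetic overview**

- Feature: in the oxolane ring (O1, C2 with the 3,4-dimethoxyphenyl group, C3, C4, C5 with the 3,4,5-trimethoxyphenyl group) the methyl groups on C3 and C4 are cis to each other and trans to the two cis aryl groups. Both methyl carbons can therefore be delivered together to the free face of a C3=C4 alkene.
- C3–CH3 and C4–CH3 come from the cis-fused dichlorocyclobutanone 15 (C(O)–CCl2 cleavage, then reduction of the CO2Me and CHCl2 arms). 15 comes from dichloroketene and the cis-2,5-diaryl-2,5-dihydrofuran 12.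
- 12 comes from ring-closing metathesis of the bis-allylic ether 11. 11 comes from iridium-catalysed allylic etherification of (S)-alcohol 4 with cinnamyl carbonate 8 (C5 set by the catalyst, C2 by kinetic resolution).
- Ring order: the oxolane ring is made first (metathesis), the cyclobutanone is fused on in the key step and opened again; only the oxolane remains.

Key step: step 7

Remark (numbering): the ring numbering O1, C2 (3,4-dimethoxyphenyl), C3, C4, C5 (3,4,5-trimethoxyphenyl) is used for all oxolane intermediates.

Assumption 1: the ligand made from (R)-BINOL and bis[(R)-1-phenylethyl]amine is taken, by analogy with etherifications and aminations of (E)-cinnamyl carbonates, to give (R)-1-arylallyl ethers; if the sense is the opposite, the enantiomeric ligand is used and nothing else changes.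

Assumption 2: dichloroketene may add to 12 in either orientation; both cyclobutanones converge on 19 through steps 8–11 and are carried on together, and the structures are drawn for the isomer with the carbonyl on C3.

**Route**

Step 1
Reactants: 1 3,4-dimethoxybenzaldehyde; 2 vinylmagnesium bromide
Product: 3 racemic 1-(3,4-dimethoxyphenyl)prop-2-en-1-ol
Conditions: 2 (1.2 equiv), THF, 0 °C; aq. NH4Cl
Reagents that add atoms: none
Why: Grignard 1,2-addition to an aryl aldehyde is fast and clean at 0 °C; the carbinol centre is formed racemic and is resolved in step 2.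

Step 2
Reactants: 3 racemic 1-(3,4-dimethoxyphenyl)prop-2-en-1-ol
Product: 4 (S)-1-(3,4-dimethoxyphenyl)prop-2-en-1-ol
Conditions: Ti(OiPr)4 (0.15 equiv), L-(+)-diisopropyl tartrate (0.2 equiv), t-BuOOH (0.6 equiv, in decane), 4 Å MS, CH2Cl2, −20 °C; stopped shortly after half conversion; chromatography
Reagents that add atoms: none
Why: Sharpless kinetic resolution of a secondary allylic alcohol: with L-(+)-tartrate the titanium catalyst should epoxidise the (R)-enantiomer much faster, so the (S)-alcohol is recovered enantioenriched.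

Step 3
Reactants: 5 (E)-3-(3,4,5-trimethoxyphenyl)acrylic acid
Product: 7 (E)-3-(3,4,5-trimethoxyphenyl)prop-2-en-1-ol, via mixed carbonic anhydride 6 (not isolated)
Conditions: ClCO2Et, Et3N, THF, −10 °C; filtration; NaBH4, THF/H2O, 0 °C → rt
Reagents that add atoms: none
Why: Reduction of a carboxylic acid through its mixed carbonic anhydride with NaBH4 is selective for the acyl carbon and should leave the conjugated (E)-alkene untouched.

Step 4
Reactants: 7 (E)-3-(3,4,5-trimethoxyphenyl)prop-2-en-1-ol
Product: 8 tert-butyl (E)-3-(3,4,5-trimethoxyphenyl)prop-2-en-1-yl carbonate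
Conditions: Boc2O, n-Bu4NHSO4 (cat.), 30% aq. NaOH, CH2Cl2, 0 °C → rt
Reagents that add atoms: di-tert-butyl dicarbonate, CC(C)(C)OC(=O)OC(=O)OC(C)(C)C
Why: Phase-transfer O-acylation of a primary allylic alcohol; the tert-butyl carbonate is chosen because it resists acyl transfer to the alkoxide used in step 5 and its leaving group is too hindered to compete as a nucleophile.

Step 5
Reactants: 4 (S)-1-(3,4-dimethoxyphenyl)prop-2-en-1-ol; 8 tert-butyl (E)-3-(3,4,5-trimethoxyphenyl)prop-2-en-1-yl carbonate
Product: 11 (S)-1-(3,4-dimethoxyphenyl)allyl (R)-1-(3,4,5-trimethoxyphenyl)allyl ether, via lithium alkoxide 9 (not isolated), via copper alkoxide 10 (not isolated)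
Conditions: 4 (1.3 equiv), n-BuLi, THF, 0 °C; CuI, rt; then 8, [Ir(cod)Cl]2 (2 mol%), (Ra,R,R)-phosphoramidite from (R)-BINOL and bis[(R)-1-phenylethyl]amine (4 mol%, catalyst pre-activated with n-PrNH2), THF, rt
Reagents that add atoms: none
Why: Iridium-catalysed branch-selective asymmetric allylic etherification with a monovalent copper alkoxide of a secondary alcohol: oxygen attacks the aryl-substituted terminus of the allyl–iridium intermediate, the new C–O stereocentre (R) is set by the cyclometalated iridium–phosphoramidite catalyst (catalyst control), and the (S) centre of 4 is carried in unchanged because its C–O bond is not touched.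

Step 6
Reactants: 11 (S)-1-(3,4-dimethoxyphenyl)allyl (R)-1-(3,4,5-trimethoxyphenyl)allyl ether
Product: 12 (2S,5R)-2-(3,4-dimethoxyphenyl)-5-(3,4,5-trimethoxyphenyl)-2,5-dihydrofuran
Conditions: second-generation Grubbs catalyst (H2IMes)(PCy3)Cl2Ru=CHPh (3 mol%), 1,4-benzoquinone (10 mol%), CH2Cl2 (0.02 M), 40 °C, Ar; filtered through basic alumina and used at once
Reagents that add atoms: none
Why: Ring-closing metathesis of a 1,6-diene to a 2,5-dihydrofuran driven by loss of ethylene; no stereocentre is touched, so the (S,R) ether can only give the cis-2,5-diaryl ring.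

Step 7
Reactants: 12 (2S,5R)-2-(3,4-dimethoxyphenyl)-5-(3,4,5-trimethoxyphenyl)-2,5-dihydrofuran; 13 trichloroacetyl chloride
Product: 15 (1R,2R,4S,5S)-7,7-dichloro-4-(3,4-dimethoxyphenyl)-2-(3,4,5-trimethoxyphenyl)-3-oxabicyclo[3.2.0]heptan-6-one, via dichloroketene 14 (not isolated)
Conditions: Zn(Cu) couple (3 equiv), 13 (2 equiv, slow addition), Et2O/DME, 20–35 °C, Ar; filtration, cold aq. NaHCO3 wash
Reagents that add atoms: none
Why: Dichloroketene, formed by zinc dechlorination of 13, adds to the C3=C4 bond of 12 in a concerted but asynchronous (2+2) process in which the electrophilic central carbon of the ketene bonds first and the alkene reacts suprafacially; the closest known reactions are the additions of dichloroketene to cyclopentene and to the parent 2,5-dihydrofuran. The cyclobutanone ring is closed by this intermolecular cycloaddition itself, both C–C bonds arising on the same alkene face, so the ring fusion is necessarily cis. The two new stereocentres (C3 and C4) are set by the substrate: the cis aryl groups at C2 and C5 cover one face of the nearly flat five-membered ring, the ketene approaches from the other, and both new carbons end up trans to the aryl groups. The step needs facial selectivity only, because either orientation of the ketene gives a cyclobutanone whose two carbons both become methyl groups. Reaction at the alkene rather than at the ring oxygen is helped by the two aryl-bearing carbons that flank the oxygen, and DME binds ZnCl2 so that the bis-benzylic allylic ether is not ionised.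

Step 8
Reactants: 15 (1R,2R,4S,5S)-7,7-dichloro-4-(3,4-dimethoxyphenyl)-2-(3,4,5-trimethoxyphenyl)-3-oxabicyclo[3.2.0]heptan-6-one
Product: 16 methyl (2S,3S,4R,5R)-4-(dichloromethyl)-2-(3,4-dimethoxyphenyl)-5-(3,4,5-trimethoxyphenyl)oxolane-3-carboxylate
Conditions: NaOMe (0.2 equiv), MeOH/THF, −20 → 0 °C; AcOH quench
Reagents that add atoms: methanol (as methoxide), CO
Why: Haloform-type cleavage of an α,α-dichlorocyclobutanone: methoxide adds to the strained carbonyl and the tetrahedral intermediate expels the dichloromethyl carbanion, which methanol protonates with regeneration of methoxide, so both ring-fusion centres are retained; catalytic base at low temperature is used so that the ester-bearing centre C3 is not equilibrated.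

Step 9
Reactants: 16 methyl (2S,3S,4R,5R)-4-(dichloromethyl)-2-(3,4-dimethoxyphenyl)-5-(3,4,5-trimethoxyphenyl)oxolane-3-carboxylate
Product: 17 [(2S,3R,4R,5R)-4-(dichloromethyl)-2-(3,4-dimethoxyphenyl)-5-(3,4,5-trimethoxyphenyl)oxolan-3-yl]methanol
Conditions: i-Bu2AlH (3 equiv), CH2Cl2, −78 → −20 °C; aq. Rochelle salt
Reagents that add atoms: none
Why: Reduction of an ester to the primary alcohol by the non-basic hydride i-Bu2AlH at low temperature, which does not touch alkyl chlorides or benzylic ethers and affects no stereocentre.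

Step 10
Reactants: 17 [(2S,3R,4R,5R)-4-(dichloromethyl)-2-(3,4-dimethoxyphenyl)-5-(3,4,5-trimethoxyphenyl)oxolan-3-yl]methanol
Product: 18 (2S,3S,4R,5R)-4-(dichloromethyl)-2-(3,4-dimethoxyphenyl)-3-(iodomethyl)-5-(3,4,5-trimethoxyphenyl)oxolane
Conditions: I2, PPh3, imidazole, CH2Cl2, 0 °C → rt
Reagents that add atoms: iodine, II
Why: Appel-type iodination converts the primary alcohol into the iodide by SN2 displacement of an alkoxyphosphonium ion at a CH2 group under nearly neutral conditions, so no stereocentre is involved.

Step 11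
Reactants: 18 (2S,3S,4R,5R)-4-(dichloromethyl)-2-(3,4-dimethoxyphenyl)-3-(iodomethyl)-5-(3,4,5-trimethoxyphenyl)oxolane
Product: 19 (2S,3S,4R,5R)-2-(3,4-dimethoxyphenyl)-3,4-dimethyl-5-(3,4,5-trimethoxyphenyl)oxolane
Conditions: Bu3SnH (8 equiv, 0.5 M), 1,1'-azobis(cyclohexanecarbonitrile) (in portions), toluene, 110 °C; chromatography on K2CO3-doped silica
Reagents that add atoms: none
Why: Radical-chain hydrodehalogenation with Bu3SnH: stannyl radicals abstract the iodine and then both chlorines and each carbon radical is quenched by hydrogen transfer at an exocyclic carbon, so the four ring stereocentres are not touched; excess stannane at high concentration and a high-temperature initiator serve the slow primary C–Cl abstraction and outrun ring fragmentation.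

**Compound list**

1 | 3,4-dimethoxybenzaldehyde | COc1ccc(C=O)cc1OC | starting material
2 | vinylmagnesium bromide | C=C[Mg]Br | starting material
3 | racemic 1-(3,4-dimethoxyphenyl)prop-2-en-1-ol | COc1ccc(C(O)C=C)cc1OC | intermediate
4 | (S)-1-(3,4-dimethoxyphenyl)prop-2-en-1-ol | COc1ccc([C@H](C=C)O)cc1OC | intermediate
5 | (E)-3-(3,4,5-trimethoxyphenyl)acrylic acid | COc1cc(/C=C/C(=O)O)cc(OC)c1OC | starting material
6 | ethoxycarbonyl (E)-3-(3,4,5-trimethoxyphenyl)acrylate (mixed carbonic anhydride, not isolated) | COc1cc(/C=C/C(=O)OC(=O)OCC)cc(OC)c1OC | intermediate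
7 | (E)-3-(3,4,5-trimethoxyphenyl)prop-2-en-1-ol | COc1cc(/C=C/CO)cc(OC)c1OC | intermediate
8 | tert-butyl (E)-3-(3,4,5-trimethoxyphenyl)prop-2-en-1-yl carbonate | COc1cc(/C=C/COC(=O)OC(C)(C)C)cc(OC)c1OC | intermediate
9 | lithium (S)-1-(3,4-dimethoxyphenyl)prop-2-en-1-olate (not isolated) | COc1ccc([C@H](C=C)O[Li])cc1OC | intermediate
10 | monovalent copper (S)-1-(3,4-dimethoxyphenyl)prop-2-en-1-olate (not isolated) | COc1ccc([C@H](C=C)O[Cu])cc1OC | intermediate
11 | (S)-1-(3,4-dimethoxyphenyl)allyl (R)-1-(3,4,5-trimethoxyphenyl)allyl ether | COc1ccc([C@H](C=C)O[C@H](C=C)c2cc(OC)c(OC)c(OC)c2)cc1OC | intermediate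
12 | (2S,5R)-2-(3,4-dimethoxyphenyl)-5-(3,4,5-trimethoxyphenyl)-2,5-dihydrofuran (aryl groups cis) | COc1ccc([C@H]2O[C@@H](c3cc(OC)c(OC)c(OC)c3)C=C2)cc1OC | intermediate
13 | trichloroacetyl chloride | ClC(Cl)(Cl)C(Cl)=O | starting material
14 | dichloroketene (not isolated) | ClC(Cl)=C=O | intermediate
15 | (1R,2R,4S,5S)-7,7-dichloro-4-(3,4-dimethoxyphenyl)-2-(3,4,5-trimethoxyphenyl)-3-oxabicyclo[3.2.0]heptan-6-one (cis-fused, four-membered ring trans to both aryl groups, carbonyl on oxolane C3) | COc1ccc([C@H]2O[C@@H](c3cc(OC)c(OC)c(OC)c3)[C@H]3[C@@H]2C(=O)C3(Cl)Cl)cc1OC | intermediate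
16 | methyl (2S,3S,4R,5R)-4-(dichloromethyl)-2-(3,4-dimethoxyphenyl)-5-(3,4,5-trimethoxyphenyl)oxolane-3-carboxylate (CO2Me and CHCl2 cis, both trans to the aryl groups) | COc1ccc([C@H]2O[C@@H](c3cc(OC)c(OC)c(OC)c3)[C@H](C(Cl)Cl)[C@@H]2C(=O)OC)cc1OC | intermediate
17 | [(2S,3R,4R,5R)-4-(dichloromethyl)-2-(3,4-dimethoxyphenyl)-5-(3,4,5-trimethoxyphenyl)oxolan-3-yl]methanol | COc1ccc([C@H]2O[C@@H](c3cc(OC)c(OC)c(OC)c3)[C@H](C(Cl)Cl)[C@@H]2CO)cc1OC | intermediate
18 | (2S,3S,4R,5R)-4-(dichloromethyl)-2-(3,4-dimethoxyphenyl)-3-(iodomethyl)-5-(3,4,5-trimethoxyphenyl)oxolane | COc1ccc([C@H]2O[C@@H](c3cc(OC)c(OC)c(OC)c3)[C@H](C(Cl)Cl)[C@@H]2CI)cc1OC | intermediate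
19 | (2S,3S,4R,5R)-2-(3,4-dimethoxyphenyl)-3,4-dimethyl-5-(3,4,5-trimethoxyphenyl)oxolane | COc1ccc([C@H]2O[C@@H](c3cc(OC)c(OC)c(OC)c3)[C@H](C)[C@@H]2C)cc1OC | target

**Step count and risks**

Total step count: 11. Longest linear sequence: 9 steps (5 → 7 → 8 → 11 → 12 → 15 → 16 → 17 → 18 → 19; the branch from 1 is equally long).

Steps most likely to fail:

Step 7 (key cycloaddition). The ketene may be intercepted by the ring oxygen (acyl oxonium formation followed by C–O cleavage or a ketene–Claisen shift). It may also oligomerise faster than it adds to an alkene that is deactivated by two allylic C–O bonds. ZnCl2 may ionise the bis-benzylic allylic ether, so that the ring aromatises to the furan. The fallback sets out from 12 and replaces the cycloaddition by a palladium-catalysed syn bis(methoxycarbonylation) [PdCl2 (5 mol%), CuCl2, NaOAc, CO (3 atm), MeOH, rt]. A Pd–CO2Me unit should add to the alkene face away from the aryl groups, and CO insertion and methanolysis proceed with retention. This should give dimethyl (2S,3S,4R,5R)-2-(3,4-dimethoxyphenyl)-5-(3,4,5-trimethoxyphenyl)oxolane-3,4-dicarboxylate F1. LiAlH4 (THF, 0 °C) should reduce it to [(2S,3R,4S,5R)-2-(3,4-dimethoxyphenyl)-5-(3,4,5-trimethoxyphenyl)oxolane-3,4-diyl]dimethanol F2. MsCl/Et3N (CH2Cl2, −20 °C, excess reagent so that no hydroxy mesylate survives to cyclise) should give [(2S,3R,4S,5R)-2-(3,4-dimethoxyphenyl)-5-(3,4,5-trimethoxyphenyl)oxolane-3,4-diyl]bis(methylene) dimethanesulfonate F3. LiAlH4 (THF, reflux) should then displace both sulfonates by hydride, and the fallback comes back to the route at 19.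

Step 8 (ring opening). Under methoxide the ester enolate of 16 may form, which would equilibrate C3 or expel the ring oxygen by β-elimination; a semibenzilic shift to a cyclopropane ester may also compete with C–C cleavage. The fallback sets out from 15 and changes the nucleophile to hydroxide (LiOH, THF/H2O, 0 °C). The cleavage product is then a carboxylate, which cannot be deprotonated at C3 under the conditions. Acidification to pH 4 should give (2S,3S,4R,5R)-4-(dichloromethyl)-2-(3,4-dimethoxyphenyl)-5-(3,4,5-trimethoxyphenyl)oxolane-3-carboxylic acid F4. The electrophilic reductant BH3·SMe2 (THF, 0 °C → rt) should reduce F4 to the alcohol, and the fallback comes back to the route at 17.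

Step 11 (global dehalogenation). The radical chain may stall at the primary chloride once the iodine and the first chlorine are removed, and forcing conditions raise the chance of ring fragmentation of the exocyclic radicals. The fallback sets out from 18 and uses the radical chain only for the two easy bonds [Bu3SnH (2.2 equiv), AIBN, benzene, 80 °C], which should give (2S,3S,4R,5R)-4-(chloromethyl)-2-(3,4-dimethoxyphenyl)-3-methyl-5-(3,4,5-trimethoxyphenyl)oxolane F5. The remaining primary C–Cl bond is then cut by a polar mechanism, SN2 displacement by hydride with LiEt3BH (THF, 65 °C), and the fallback comes back to the route at 19.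

**Further compounds**

F1 | step 7 | dimethyl (2S,3S,4R,5R)-2-(3,4-dimethoxyphenyl)-5-(3,4,5-trimethoxyphenyl)oxolane-3,4-dicarboxylate | COc1ccc([C@H]2O[C@@H](c3cc(OC)c(OC)c(OC)c3)[C@H](C(=O)OC)[C@@H]2C(=O)OC)cc1OC
F2 | step 7 | [(2S,3R,4S,5R)-2-(3,4-dimethoxyphenyl)-5-(3,4,5-trimethoxyphenyl)oxolane-3,4-diyl]dimethanol | COc1ccc([C@H]2O[C@@H](c3cc(OC)c(OC)c(OC)c3)[C@H](CO)[C@@H]2CO)cc1OC
F3 | step 7 | [(2S,3R,4S,5R)-2-(3,4-dimethoxyphenyl)-5-(3,4,5-trimethoxyphenyl)oxolane-3,4-diyl]bis(methylene) dimethanesulfonate | COc1ccc([C@H]2O[C@@H](c3cc(OC)c(OC)c(OC)c3)[C@H](COS(C)(=O)=O)[C@@H]2COS(C)(=O)=O)cc1OC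
F4 | step 8 | (2S,3S,4R,5R)-4-(dichloromethyl)-2-(3,4-dimethoxyphenyl)-5-(3,4,5-trimethoxyphenyl)oxolane-3-carboxylic acid | COc1ccc([C@H]2O[C@@H](c3cc(OC)c(OC)c(OC)c3)[C@H](C(Cl)Cl)[C@@H]2C(=O)O)cc1OC
F5 | step 11 | (2S,3S,4R,5R)-4-(chloromethyl)-2-(3,4-dimethoxyphenyl)-3-methyl-5-(3,4,5-trimethoxyphenyl)oxolane | COc1ccc([C@H]2O[C@@H](c3cc(OC)c(OC)c(OC)c3)[C@H](CCl)[C@@H]2C)cc1OC
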